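## Analysis of the target

The target 19 is a tetrasubstituted benzene. Numbered from the carboxyl-bearing carbon, C1 carries CO2H, C2 a free phenol, C4 a methyl ether and C6 a thirteen-carbon chain: C1′ is the benzylic CH2, C2′ a ketone, C3′–C12′ methylenes and C13′ a primary alcohol. C3 and C5 are unsubstituted. There is no stereocentre, so nothing has to be controlled; any centre made on the way must disappear again. The sensitive array is the acid at C1 next to the C2′ ketone: a 2-(2-oxoalkyl)benzoic acid is in ring–chain equilibrium with its lactol and dehydrates to the 3-alkylisocoumarin under strong or hot acid. As an ester under base, the same array lets the C3′ enolate attack the ester carbon and close a naphthalene-1,3-diol. The acid is also an electron-rich salicylic acid and can lose CO2 in hot acid. The difficulty therefore lies in the contiguous C6–C1–C2 triad with the carboxyl in the middle, in telling the C2 and C4 oxygens apart, and in the order in which ester, ketone and alcohol are unmasked. The strategy rests on the 1,3-relationship of the C2 and C4 oxygens with the carboxyl on C1. At the dihydro level the ring is a 6-substituted 2,4-dioxocyclohexane-1-carboxylate, in which the C2 oxygen is the hydrogen-bonded enol of a β-keto ester and the C4 oxygen is a free vinylogous acid, so the two oxygens are different from the moment the ring exists.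

## Retrosynthetic reasoning

Positions are discussed in the target numbering above; compound names use their own locants.

**19 ⇒ 18.** The O–benzyl bond at C13′ is cut last. The free keto acid is then released by neutral hydrogenolysis, with no acid or base present that could dehydrate the lactol. The aryl–CH2–C(=O) unit has no benzylic C–O bond, so only the benzyl ether of 18 should be lost.

**18 ⇒ 16 (through 17).** The methyl ester and the C2′ dioxolane are removed in that order. The ester has to be hydrolysed by aqueous base while the ketone is still masked (17), because a free C2′ ketone beside an ester under base invites C3′-enolate acylation and enol-lactone formation. Once the carboxylate exists it is no longer an electrophile, and dilute aqueous acid at room temperature can unmask the ketone.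

**16 ⇒ 15.** The C4 O–CH3 bond is cut. In 15 the C2 hydroxyl sits in a six-membered hydrogen bond to the ester carbonyl. The C4 hydroxyl is para to the ester, more acidic and unhindered, so one equivalent of a mild base and a methylating agent should reach it alone.

**15 ⇒ 13.** The arene is taken back to the saturated dione; forward, a double bond must be introduced between C1 and C6 without harming the dioxolane. A halogen-mediated aromatisation in a hot alcohol would methylate and dehydrogenate in one pot, but it liberates hydrogen halide, which would exchange or cleave the dioxolane and expose the side-chain ketone during the aromatisation. The dehydrogenation is therefore run under basic, then buffered conditions. A selenium group is placed on C1 through the dianion (14) and leaves by syn elimination with H6, and tautomerisation gives 15. Methylation follows aromatisation because the phenol pair of 15 is differentiated more reliably than the two enol oxygens of 13.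

**13 ⇒ 10 + 11 (key disconnection).** The C1–C6 and C3–C4 bonds are cut. This divides the ring into a four-carbon nucleophile 11, which brings C1 with its ester, C2 with its oxygen and C3, and an electrophile 10, whose ester carbon becomes C4 with its oxygen and whose β-carbon becomes C6 with the whole side chain. All four substituent positions then follow from connectivity, and the C2′ carbonyl, masked as a dioxolane, stays out of the condensation. Forward, conjugate addition must outrun deprotonation at the γ-carbon of 10, and the methyl carbon of adduct 12 must then close onto the ester.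

**10 ⇒ 8 + 9.** The C=C bond of the butenoate is cut. A stabilised phosphorane adds the two-carbon ester unit to aldehyde 8 under neutral conditions, which suits a base-sensitive β-ketal aldehyde.

**8 ⇒ 7 ⇒ 6.** The aldehyde comes from ester 7 by partial hydride reduction. The dioxolane must be in place before the reduction, so the ketone of 6 is ketalised first.

**6 ⇒ 3 + 4, and 3 ⇒ 1.** The C2–C3 bond of keto ester 6 is cut back to acid 3 and the malonate equivalent 4 (acylation, then alcoholysis with decarboxylation). Acid 3 comes from 1 by O-benzylation. Compound 1 supplies C2′ to C13′ with both ends already differentiated.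

## Alternatives that were turned down

**Alternative 1: aryne insertion into a malonate.**
- Disconnection: the C6–C1′ and C1–carboxyl bonds are cut together.
- Forward key step: fluoride (CsF) releases the aryne from 3,5-dimethoxy-2-(trimethylsilyl)phenyl trifluoromethanesulfonate A1. A malonic diester carbanion adds to the aryne carbon remote from the neighbouring methoxy group, and the aryl anion takes an ester group by acyl transfer, giving dimethyl 3,5-dimethoxyhomophthalate A2.
- For: both ortho C–C bonds are made in one step on an intact arene, with the regiochemistry steered by the methoxy group. No dehydrogenation is needed.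
- Against: what arrives at C1′ is an acetate, not the chain. The two esters must be told apart, the arylacetic acid turned into the C2′ ketone with an eleven-carbon organometallic, and the ether at C2 cleaved selectively (BCl3) next to the carbonyl. A1 itself needs several steps.
- Comparison: it is stronger on convergence and avoids any oxidation-level change of the ring. The chosen route has the complete chain, with C2′ at the ketone level, in place before the ring is made. It differentiates the phenols by construction and is not longer.

**Alternative 2: indanone as a latent keto acid.**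
- Disconnection: the C1–carboxyl carbon bond.
- Forward key step: the acid chloride of 13-acetoxy-2-(3,5-dimethoxybenzyl)tridecanoic acid A3, made with (COCl)2, undergoes Friedel–Crafts acylation with SnCl4 at either of the two equivalent ring carbons ortho to the tether. This gives racemic 11-(5,7-dimethoxy-1-oxoindan-2-yl)undecyl acetate A4. Later α-oxidation and cleavage of the C1–C2 bond of the indanone would unveil the carboxyl and the C2′ ketone together.
- For: the symmetrical arene removes any regiochemical question, every step is robust, and one cleavage delivers both carbonyl groups at the right oxidation level.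
- Against: a ring and a stereocentre are built only to be destroyed. The α-hydroxylation and cleavage add two steps, the methoxy group peri to the carbonyl must be demethylated selectively, and the acetate removed.
- Comparison: it is stronger on step-by-step reliability. The chosen route is shorter, forms the arene with the oxygens already distinguished and needs no aryl ether cleavage.

**Alternative 3: carboxylate-directed C–H acylmethylation.**
- Disconnection: the C6–C1′ bond.
- Forward key step: with [Cp*RhCl2]2, AgSbF6 and NaOAc (trivalent rhodium), the only free ortho C–H bond of 2-(benzyloxy)-4-methoxybenzoic acid A5 is metalated. The sulfoxonium ylide 13-(tert-butyldimethylsilyloxy)-1-[dimethyl(oxo)-λ6-sulfanylidene]tridecan-2-one A6 transfers its acylmethyl carbene, and the keto acid closes to 8-(benzyloxy)-3-[11-(tert-butyldimethylsilyloxy)undecyl]-6-methoxyisochromen-1-one A7.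
- For: it is the shortest and most convergent plan. The oxygen pattern is bought with the arene, and C2 is blocked, so the site of C–H activation is fixed.
- Against: the metalation has to occur on a carboxylate twisted by the 2-alkoxy group, the benzyl ether offers a competing site for cyclometalation, and the ylide is an enolisable alkyl ketone type. The product is the enol lactone, which must be opened by hydroxide, and three different protecting groups remain to be removed.
- Comparison: it is clearly stronger on step count. The chosen route offers a key step that needs only an alkoxide and two commodity esters, whose positional outcome follows from connectivity and not from directing-group geometry. It also reaches the keto acid without passing through the isocoumarin.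

Key step: step 6

Remark on the chemistry: 19 is treated as the open keto acid; its cyclic lactol is a ring–chain tautomer of the same compound. All chiral intermediates are racemic, and their centres vanish on aromatisation.

## Route

Step 1
Reactants: 1 12-hydroxydodecanoic acid
Product: 3 12-(benzyloxy)dodecanoic acid, via benzyl ester 2 (not isolated)
Conditions: NaH (3 equiv), BnBr (2.4 equiv), n-Bu4NI (cat.), THF/DMF, 0 °C to rt; then aq. NaOH, MeOH, 60 °C; HCl to pH 2
Reagents that add atoms: benzyl bromide, BrCc1ccccc1; sodium hydroxide, [Na+].[OH-]
Why: Williamson etherification of the alkoxide; the carboxylate is benzylated as well, and the benzyl ester 2 is saponified in the same pot while the ether stays.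

Step 2
Reactants: 3 12-(benzyloxy)dodecanoic acid; 4 2,2-dimethyl-1,3-dioxane-4,6-dione (Meldrum's acid)
Product: 6 methyl 14-(benzyloxy)-3-oxotetradecanoate, via acyl Meldrum's acid 5 (not isolated)
Conditions: DCC, DMAP, CH2Cl2, 0 °C to rt; filter; then MeOH, reflux
Reagents that add atoms: methanol, CO
Why: Carbodiimide-mediated C-acylation of 4, then methanolysis of 5 with loss of acetone and CO2; this is the standard two-carbon homologation of an acid to a β-keto ester.

Step 3
Reactants: 6 methyl 14-(benzyloxy)-3-oxotetradecanoate
Product: 7 methyl 2-{2-[11-(benzyloxy)undecyl]-1,3-dioxolan-2-yl}acetate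
Conditions: HOCH2CH2OH (5 equiv), TsOH·H2O (cat.), benzene, Dean–Stark, reflux
Reagents that add atoms: ethylene glycol, OCCO
Why: Acid-catalysed ketalisation of the ketone with azeotropic removal of water; the ester carbonyl does not ketalise and the benzyl ether is inert.

Step 4
Reactants: 7 methyl 2-{2-[11-(benzyloxy)undecyl]-1,3-dioxolan-2-yl}acetate
Product: 8 2-{2-[11-(benzyloxy)undecyl]-1,3-dioxolan-2-yl}acetaldehyde
Conditions: i-Bu2AlH (1.1 equiv), CH2Cl2, −78 °C; MeOH, then aq. potassium sodium tartrate
Reagents that add atoms: none
Why: Partial reduction of an ester with i-Bu2AlH; the aluminium hemiacetal is held at −78 °C, helped by chelation to a dioxolane oxygen, and gives the aldehyde only on work-up.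

Step 5
Reactants: 8 2-{2-[11-(benzyloxy)undecyl]-1,3-dioxolan-2-yl}acetaldehyde; 9 methyl (triphenylphosphoranylidene)acetate
Product: 10 methyl (E)-4-{2-[11-(benzyloxy)undecyl]-1,3-dioxolan-2-yl}but-2-enoate
Conditions: CH2Cl2, rt (crude 8 used at once)
Reagents that add atoms: none
Why: Wittig olefination with a stabilised ylide, which should give the E-enoate; the neutral conditions spare the β-ketal aldehyde from elimination.

Step 6
Reactants: 10 methyl (E)-4-{2-[11-(benzyloxy)undecyl]-1,3-dioxolan-2-yl}but-2-enoate; 11 methyl acetoacetate
Product: 13 racemic methyl trans-2-({2-[11-(benzyloxy)undecyl]-1,3-dioxolan-2-yl}methyl)-4,6-dioxocyclohexane-1-carboxylate, via Michael adduct 12 (not isolated)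
Conditions: 11 (1.3 equiv), NaOMe (1.1 equiv), dry MeOH, rt, then reflux; cold 1 M HCl to pH 4, EtOAc
Reagents that add atoms: none
Why: The sodium enolate of 11 adds through its C2 to the β-carbon of 10 (Michael addition, C1–C6 bond), and methanol protonates the resulting ester enolate to give 12. Under equilibrating methoxide the acetyl methyl group of 12 is deprotonated to a small extent and attacks the distal ester carbonyl (Claisen condensation of the Dieckmann type, C3–C4 bond) in the 6-exo-trig mode; loss of methoxide and formation of the 1,3-dione enolate make the sequence irreversible. The closest known reaction type is the Michael–Claisen annulation of acetoacetates with α,β-unsaturated esters to dihydroresorcylates. No other closure is possible, because every other enolate–carbonyl pairing in 12 would give a four-membered ring, so the positions of the ester, both oxygens and the side chain follow from connectivity. The two stereocentres (C1 and C6) form as a racemate; C1 is an epimerisable β-keto ester carbon and should settle trans to the C6 substituent under thermodynamic control, and both centres vanish on aromatisation, so no stereocontrol is needed. The step needs conjugate addition to be faster than deprotonation at the γ-carbon of 10, which would move the double bond and could open the dioxolane by vinylogous β-elimination. This is secured by keeping 11 in excess over NaOMe during the room-temperature stage, so that the only base present is the soft, weakly basic acetoacetate enolate, and by heating only after 10 is consumed. The dioxolane is inert to alkoxide and keeps the C2′ carbonyl out of the condensation, and the work-up is a brief cold acidification so that the ketal survives.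

Step 7
Reactants: 13 racemic methyl trans-2-({2-[11-(benzyloxy)undecyl]-1,3-dioxolan-2-yl}methyl)-4,6-dioxocyclohexane-1-carboxylate
Product: 15 methyl 2-({2-[11-(benzyloxy)undecyl]-1,3-dioxolan-2-yl}methyl)-4,6-dihydroxybenzoate, via selenide 14 (not isolated)
Conditions: LiN(i-Pr)2 (2.2 equiv), THF, −78 to −20 °C; PhSeBr (1.05 equiv), −78 °C; then 30% H2O2, pyridine, CH2Cl2, 0 °C to rt
Reagents that add atoms: none
Why: Two equivalents of LiN(i-Pr)2 give the dianion (dione enolate plus the ester-stabilised C1 carbanion), which should take the selenium electrophile at C1 trans to the C6 substituent. Oxidation at selenium is followed by syn elimination with the cis H6 (selenoxide elimination), and the dienone tautomerises to the resorcylate. The medium is basic and then pyridine-buffered, so the dioxolane and benzyl ether should persist.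

Step 8
Reactants: 15 methyl 2-({2-[11-(benzyloxy)undecyl]-1,3-dioxolan-2-yl}methyl)-4,6-dihydroxybenzoate
Product: 16 methyl 2-({2-[11-(benzyloxy)undecyl]-1,3-dioxolan-2-yl}methyl)-6-hydroxy-4-methoxybenzoate
Conditions: K2CO3 (1.1 equiv), MeI (1.1 equiv), acetone, rt
Reagents that add atoms: iodomethane, CI
Why: Regioselective Williamson O-methylation; the hydroxyl para to the ester is the more acidic and is free, while the ortho hydroxyl is held in a hydrogen bond to the ester carbonyl and should not react with one equivalent of reagent.

Step 9
Reactants: 16 methyl 2-({2-[11-(benzyloxy)undecyl]-1,3-dioxolan-2-yl}methyl)-6-hydroxy-4-methoxybenzoate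
Product: 18 2-[13-(benzyloxy)-2-oxotridecyl]-6-hydroxy-4-methoxybenzoic acid, via ketal acid 17 (not isolated)
Conditions: KOH (10 equiv), DMSO/H2O, 80 °C; acidify cold, extract; then 1 M HCl/THF, rt
Reagents that add atoms: potassium hydroxide, [K+].[OH-]; water, O
Why: Saponification of the hindered salicylate needs hot concentrated hydroxide, to which the ketal and benzyl ether are stable, and with the ketone still masked no enolate can attack the ester. Dilute aqueous acid at room temperature then hydrolyses the dioxolane of 17; these conditions should be too mild for dehydration to the isocoumarin or for decarboxylation.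

Step 10
Reactants: 18 2-[13-(benzyloxy)-2-oxotridecyl]-6-hydroxy-4-methoxybenzoic acid
Product: 19 2-hydroxy-6-(13-hydroxy-2-oxotridecyl)-4-methoxybenzoic acid (CNP0165592.0)
Conditions: H2 (1 atm), 10% Pd on carbon, EtOAc, rt
Reagents that add atoms: none
Why: Hydrogenolysis of the alkyl benzyl ether under neutral conditions; the arene, the ketone and the acid should not be reduced at 1 atm, and no acid or base is present that could dehydrate the keto acid.

## Compound list

1 | 12-hydroxydodecanoic acid | OCCCCCCCCCCCC(=O)O | starting material
2 | benzyl 12-(benzyloxy)dodecanoate | O=C(CCCCCCCCCCCOCc1ccccc1)OCc1ccccc1 | intermediate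
3 | 12-(benzyloxy)dodecanoic acid | OC(=O)CCCCCCCCCCCOCc1ccccc1 | intermediate
4 | 2,2-dimethyl-1,3-dioxane-4,6-dione (Meldrum's acid) | CC1(C)OC(=O)CC(=O)O1 | starting material
5 | 5-[12-(benzyloxy)-1-hydroxydodecylidene]-2,2-dimethyl-1,3-dioxane-4,6-dione | CC1(C)OC(=O)C(=C(O)CCCCCCCCCCCOCc2ccccc2)C(=O)O1 | intermediate
6 | methyl 14-(benzyloxy)-3-oxotetradecanoate | COC(=O)CC(=O)CCCCCCCCCCCOCc1ccccc1 | intermediate
7 | methyl 2-{2-[11-(benzyloxy)undecyl]-1,3-dioxolan-2-yl}acetate | COC(=O)CC1(CCCCCCCCCCCOCc2ccccc2)OCCO1 | intermediate
8 | 2-{2-[11-(benzyloxy)undecyl]-1,3-dioxolan-2-yl}acetaldehyde | O=CCC1(CCCCCCCCCCCOCc2ccccc2)OCCO1 | intermediate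
9 | methyl (triphenylphosphoranylidene)acetate | COC(=O)C=P(c1ccccc1)(c1ccccc1)c1ccccc1 | starting material
10 | methyl (E)-4-{2-[11-(benzyloxy)undecyl]-1,3-dioxolan-2-yl}but-2-enoate | COC(=O)/C=C/CC1(CCCCCCCCCCCOCc2ccccc2)OCCO1 | intermediate
11 | methyl acetoacetate | CC(=O)CC(=O)OC | starting material
12 | dimethyl 2-acetyl-3-({2-[11-(benzyloxy)undecyl]-1,3-dioxolan-2-yl}methyl)pentanedioate (racemic, mixture of diastereomers) | COC(=O)CC(CC1(CCCCCCCCCCCOCc2ccccc2)OCCO1)C(C(C)=O)C(=O)OC | intermediate
13 | racemic methyl trans-2-({2-[11-(benzyloxy)undecyl]-1,3-dioxolan-2-yl}methyl)-4,6-dioxocyclohexane-1-carboxylate (relative configuration drawn) | COC(=O)[C@@H]1C(=O)CC(=O)C[C@H]1CC1(CCCCCCCCCCCOCc2ccccc2)OCCO1 | intermediate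
14 | racemic methyl 2-({2-[11-(benzyloxy)undecyl]-1,3-dioxolan-2-yl}methyl)-4,6-dioxo-1-(phenylselanyl)cyclohexane-1-carboxylate, selenium trans to the side chain (relative configuration drawn) | COC(=O)[C@@]1([Se]c2ccccc2)C(=O)CC(=O)C[C@H]1CC1(CCCCCCCCCCCOCc2ccccc2)OCCO1 | intermediate
15 | methyl 2-({2-[11-(benzyloxy)undecyl]-1,3-dioxolan-2-yl}methyl)-4,6-dihydroxybenzoate | COC(=O)c1c(O)cc(O)cc1CC1(CCCCCCCCCCCOCc2ccccc2)OCCO1 | intermediate
16 | methyl 2-({2-[11-(benzyloxy)undecyl]-1,3-dioxolan-2-yl}methyl)-6-hydroxy-4-methoxybenzoate | COC(=O)c1c(O)cc(OC)cc1CC1(CCCCCCCCCCCOCc2ccccc2)OCCO1 | intermediate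
17 | 2-({2-[11-(benzyloxy)undecyl]-1,3-dioxolan-2-yl}methyl)-6-hydroxy-4-methoxybenzoic acid | OC(=O)c1c(O)cc(OC)cc1CC1(CCCCCCCCCCCOCc2ccccc2)OCCO1 | intermediate
18 | 2-[13-(benzyloxy)-2-oxotridecyl]-6-hydroxy-4-methoxybenzoic acid | OC(=O)c1c(O)cc(OC)cc1CC(=O)CCCCCCCCCCCOCc1ccccc1 | intermediate
19 | 2-hydroxy-6-(13-hydroxy-2-oxotridecyl)-4-methoxybenzoic acid | COc1cc(O)c(C(=O)O)c(CC(=O)CCCCCCCCCCCO)c1 | target

## Step count and least certain steps

Total step count: 10. Longest linear sequence: 10 steps (1 to 19).

**Step 6 (key step).** The conjugate addition to a β-substituted enoate is slow, so deprotonation at the γ-carbon of 10 can compete. The dienolate can move the double bond out of conjugation and open the dioxolane by vinylogous β-elimination of alkoxide. The closure can also stall at 12, which then suffers retro-Michael cleavage or, with traces of water, ester hydrolysis and decarboxylation. The fallback sets out from 8 and returns at 13, forming the ring through the C1–C6 and C2–C3 bonds instead. Wittig olefination of 8 with Ph3P=CHC(O)CH3 should give the enone (E)-5-{2-[11-(benzyloxy)undecyl]-1,3-dioxolan-2-yl}pent-3-en-2-one F1, a much stronger acceptor than 10. Dimethyl malonate adds to it with catalytic NaOMe at 0 °C to give the Michael adduct dimethyl 2-(1-{2-[11-(benzyloxy)undecyl]-1,3-dioxolan-2-yl}-4-oxopentan-2-yl)propanedioate F2. A full equivalent of NaOMe in refluxing MeOH then closes the methyl ketone onto one malonate ester to give 13.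

**Step 7.** Dianion formation may be incomplete, so that selenium is delivered to C3 between the two carbonyls, where no syn β-hydrogen exists. Selenenylation cis to the side chain would also block the elimination. The electron-rich resorcylate may be over-oxidised or selenenylated on the ring by the selenium by-products, and selenium traces may later poison the Pd catalyst of step 10. The fallback sets out from 13 and returns at 16, bypassing 15 and step 8. Me2SO4 and K2CO3 in acetone methylate the less hindered C4 oxygen to give the enol ether methyl trans-6-({2-[11-(benzyloxy)undecyl]-1,3-dioxolan-2-yl}methyl)-4-methoxy-2-oxocyclohex-3-ene-1-carboxylate F3. Any methylation at the C2 oxygen is reversed by aqueous hydroxide, which returns 13. In F3 only C1–H is acidic, so NaH and PhSeCl give the selenide methyl 6-({2-[11-(benzyloxy)undecyl]-1,3-dioxolan-2-yl}methyl)-4-methoxy-2-oxo-1-(phenylselanyl)cyclohex-3-ene-1-carboxylate F4. H2O2 with pyridine then eliminates and aromatises it to 16, a less electron-rich phenol than 15.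

**Step 9.** Hydrolysis of the doubly ortho-substituted ester is slow because the ortho phenoxide deactivates it. At the temperature needed, and on acidification, the electron-rich acid may decarboxylate, and during ketal removal the keto acid may dehydrate to the isocoumarin. The fallback sets out from 16 and returns at 18, using the neighbouring ketone to activate the ester. PPTS in aqueous acetone removes the ketal to give methyl 2-[13-(benzyloxy)-2-oxotridecyl]-6-hydroxy-4-methoxybenzoate F5. TsOH in refluxing toluene, with removal of methanol, closes the enol lactone 3-[11-(benzyloxy)undecyl]-8-hydroxy-6-methoxy-1H-isochromen-1-one F6. Aqueous KOH in THF at room temperature opens this activated lactone, and cold acidification gives 18.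

**Step 4.** Over-reduction to the primary alcohol is possible. The β-ketal aldehyde may also open its dioxolane by β-elimination towards the conjugated enal during work-up or on silica. The fallback sets out from 7 and returns at 8, separating reduction from oxidation. LiAlH4 in THF reduces 7 fully to 2-{2-[11-(benzyloxy)undecyl]-1,3-dioxolan-2-yl}ethan-1-ol F7. Parikh–Doering oxidation (SO3·pyridine, DMSO, Et3N) then gives 8 under basic, non-aqueous conditions, and 9 is added to the crude aldehyde.

## Further compounds

F1 | step 6 | (E)-5-{2-[11-(benzyloxy)undecyl]-1,3-dioxolan-2-yl}pent-3-en-2-one | CC(=O)/C=C/CC1(CCCCCCCCCCCOCc2ccccc2)OCCO1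
F2 | step 6 | dimethyl 2-(1-{2-[11-(benzyloxy)undecyl]-1,3-dioxolan-2-yl}-4-oxopentan-2-yl)propanedioate (racemic) | COC(=O)C(C(=O)OC)C(CC(C)=O)CC1(CCCCCCCCCCCOCc2ccccc2)OCCO1
F3 | step 7 | racemic methyl trans-6-({2-[11-(benzyloxy)undecyl]-1,3-dioxolan-2-yl}methyl)-4-methoxy-2-oxocyclohex-3-ene-1-carboxylate | COC(=O)[C@@H]1C(=O)C=C(OC)C[C@H]1CC1(CCCCCCCCCCCOCc2ccccc2)OCCO1
F4 | step 7 | racemic methyl 6-({2-[11-(benzyloxy)undecyl]-1,3-dioxolan-2-yl}methyl)-4-methoxy-2-oxo-1-(phenylselanyl)cyclohex-3-ene-1-carboxylate, selenium trans to the side chain | COC(=O)[C@@]1([Se]c2ccccc2)C(=O)C=C(OC)C[C@H]1CC1(CCCCCCCCCCCOCc2ccccc2)OCCO1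
F5 | step 9 | methyl 2-[13-(benzyloxy)-2-oxotridecyl]-6-hydroxy-4-methoxybenzoate | COC(=O)c1c(O)cc(OC)cc1CC(=O)CCCCCCCCCCCOCc1ccccc1
F6 | step 9 | 3-[11-(benzyloxy)undecyl]-8-hydroxy-6-methoxy-1H-isochromen-1-one | COc1cc(O)c2C(=O)OC(CCCCCCCCCCCOCc3ccccc3)=Cc2c1
F7 | step 4 | 2-{2-[11-(benzyloxy)undecyl]-1,3-dioxolan-2-yl}ethan-1-ol | OCCC1(CCCCCCCCCCCOCc2ccccc2)OCCO1
A1 | alternative 1 | 3,5-dimethoxy-2-(trimethylsilyl)phenyl trifluoromethanesulfonate | COc1cc(OC)c([Si](C)(C)C)c(OS(=O)(=O)C(F)(F)F)c1
A2 | alternative 1 | dimethyl 3,5-dimethoxyhomophthalate | COC(=O)Cc1cc(OC)cc(OC)c1C(=O)OC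
A3 | alternative 2 | 13-acetoxy-2-(3,5-dimethoxybenzyl)tridecanoic acid (racemic) | COc1cc(CC(CCCCCCCCCCCOC(C)=O)C(=O)O)cc(OC)c1
A4 | alternative 2 | racemic 11-(5,7-dimethoxy-1-oxoindan-2-yl)undecyl acetate | COc1cc2c(c(OC)c1)C(=O)C(CCCCCCCCCCCOC(C)=O)C2
A5 | alternative 3 | 2-(benzyloxy)-4-methoxybenzoic acid | COc1ccc(C(=O)O)c(OCc2ccccc2)c1
A6 | alternative 3 | 13-(tert-butyldimethylsilyloxy)-1-[dimethyl(oxo)-λ6-sulfanylidene]tridecan-2-one | CS(C)(=O)=CC(=O)CCCCCCCCCCCO[Si](C)(C)C(C)(C)C
A7 | alternative 3 | 8-(benzyloxy)-3-[11-(tert-butyldimethylsilyloxy)undecyl]-6-methoxyisochromen-1-one | COc1cc2C=C(CCCCCCCCCCCO[Si](C)(C)C(C)(C)C)OC(=O)c2c(OCc3ccccc3)c1
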